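**Plan**

- Retrosynthetic cuts: (1) the ether bond O7–C2′ of the dihydrofuran ring, formed last. (2) In one retron, the bond O1–C2 and the bond C2–C2′ at the spiro carbon C2 of the benzofuran-3(2H)-one. (3) The bond between flavan C8 and the CH2 of an aryl benzyl ketone.
- Enabling feature: spiro carbon C2 carries the ring oxygen O1, the ketone carbon C3, the aryl carbon C8 of flavan ring A and the carbon C2′ that bears O and aryl. It is therefore the carbon of an α-keto, α-aryl carbene with a phenol oxygen in 1,5-relation, and C2′ is an aldehyde carbon.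
- Forward: (+)-afzelechin (rings A, C, B bought) → benzylation and C8 bromination → Pd α-arylation of a phloroacetophenone ether → diazo transfer and phenol release → Rh carbene O–H insertion interrupted by aldol addition to 4-(benzyloxy)benzaldehyde (benzofuranone ring and quaternary centre) → hydrogenolysis → acid closure of the dihydrofuran ring.
- Stereochemistry: flavan C2 (R) and C3 (S) come from (+)-afzelechin. Spiro C2 (S) is set by a chiral zirconium BINOLate in the key step (catalyst control). C2′ (S) is relayed from the spiro centre in the last ring closure (substrate control).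

Key step: step 7

Remark 1: (+)-afzelechin (2R,3S) is taken as a purchasable chiral-pool flavan-3-ol.
Remark 2: whichever antipode of the zirconium BINOLate delivers the drawn configuration at C2 would be used in step 7.

**Route**

Step 1
Reactants: 1 (+)-afzelechin
Product: 2 (2R,3S)-3,5,7-tris(benzyloxy)-2-[4-(benzyloxy)phenyl]chromane
Conditions: BnBr (6 equiv), NaH (5 equiv), DMF, 0 °C to rt
Reagents that add atoms: benzyl bromide, BrCc1ccccc1
Why: Williamson etherification of the three phenoxides and the secondary alkoxide touches no stereocentre and installs benzyl ethers that can all be removed at the end by neutral hydrogenolysis.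

Step 2
Reactants: 2 tetra-O-benzylafzelechin
Product: 3 (2R,3S)-3,5,7-tris(benzyloxy)-2-[4-(benzyloxy)phenyl]-8-bromochromane
Conditions: NBS (1.0 equiv), CH2Cl2, −78 °C to rt
Reagents that add atoms: N-bromosuccinimide, O=C1CCC(=O)N1Br
Why: Electrophilic aromatic bromination of the phloroglucinol-type ring A should go to C8 and not C6, the regiochemistry established for per-O-benzylated flavan-3-ols, and gives the handle for C–C coupling.

Step 3
Reactants: 4 1-[2,4-bis(benzyloxy)-6-hydroxyphenyl]ethan-1-one
Product: 5 1-[2,4-bis(benzyloxy)-6-{[2-(trimethylsilyl)ethoxy]methoxy}phenyl]ethan-1-one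
Conditions: SEMCl, NaH, DMF, 0 °C
Reagents that add atoms: 2-(trimethylsilyl)ethoxymethyl chloride, C[Si](C)(C)CCOCCl
Why: Williamson-type O-alkylation of the chelated phenol gives a SEM acetal that withstands enolate and amidine bases and can later be removed by fluoride without acid, which the diazo group would not tolerate.

Step 4
Reactants: 3 8-bromoflavan; 5 SEM-protected acetophenone
Product: 6 1-[2,4-bis(benzyloxy)-6-{[2-(trimethylsilyl)ethoxy]methoxy}phenyl]-2-{(2R,3S)-3,5,7-tris(benzyloxy)-2-[4-(benzyloxy)phenyl]chroman-8-yl}ethan-1-one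
Conditions: Pd2(dba)3 (2.5 mol %), XPhos (10 mol %), NaOtBu (2.2 equiv), toluene, 80 °C
Reagents that add atoms: none
Why: Palladium-catalysed ketone α-arylation (Buchwald–Hartwig type) couples the methyl ketone enolate of 5 to the di-ortho-oxygenated aryl bromide under a bulky biarylphosphine, and the more acidic, more hindered product enolate should resist a second arylation.

Step 5
Reactants: 6 aryl benzyl ketone
Product: 7 1-[2,4-bis(benzyloxy)-6-{[2-(trimethylsilyl)ethoxy]methoxy}phenyl]-2-diazo-2-{(2R,3S)-3,5,7-tris(benzyloxy)-2-[4-(benzyloxy)phenyl]chroman-8-yl}ethan-1-one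
Conditions: p-ABSA (1.5 equiv), DBU (1.5 equiv), MeCN, 0 °C to rt
Reagents that add atoms: 4-acetamidobenzenesulfonyl azide (p-ABSA), CC(=O)Nc1ccc(cc1)S(=O)(=O)N=[N+]=[N-]
Why: Regitz diazo transfer to the doubly activated (benzylic, α-keto) methylene through its DBU enolate should give the donor/acceptor diazo ketone.

Step 6
Reactants: 7 SEM-protected diazo ketone
Product: 8 1-[2,4-bis(benzyloxy)-6-hydroxyphenyl]-2-diazo-2-{(2R,3S)-3,5,7-tris(benzyloxy)-2-[4-(benzyloxy)phenyl]chroman-8-yl}ethan-1-one
Conditions: TBAF (5 equiv), THF/DMPU, 45 °C, dark; pH 7 buffer work-up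
Reagents that add atoms: none
Why: Fluoride attack at silicon triggers fragmentation of the SEM group (loss of ethene and formaldehyde) and frees the phenol under non-acidic conditions that the diazo ketone and the benzyl ethers should tolerate.

Step 7
Reactants: 8 2-hydroxyaryl diazo ketone; 9 4-(benzyloxy)benzaldehyde
Product: 11 (2S)-4,6-bis(benzyloxy)-2-{(S)-[4-(benzyloxy)phenyl](hydroxy)methyl}-2-{(2R,3S)-3,5,7-tris(benzyloxy)-2-[4-(benzyloxy)phenyl]chroman-8-yl}benzofuran-3(2H)-one, via oxonium ylide 10 (not isolated)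
Conditions: Rh2(OAc)4 (2 mol %), Zr(OtBu)4 (15 mol %), 3,3′-diiodo-BINOL (30 mol %, its enantiomer chosen for 2S), 4 Å MS, CH2Cl2, 0 °C; 8 added slowly by syringe pump to 9 (3 equiv)
Reagents that add atoms: none
Why: Proposed new method: Rh2(OAc)4 converts 8 into an α-keto, α-aryl rhodium carbene whose electrophilic carbon is attacked by the phenol oxygen five atoms away on the aroyl ring; this forms the O1–C2 bond and closes the five-membered benzofuranone ring in an exo mode with respect to the Rh=C bond (5-exo-type), giving the protic oxonium ylide 10, which before 1,2-proton shift adds through C2 to aldehyde 9 bound to the chiral zirconium BINOLate, so that the C2–C2′ bond and the fully substituted centre arise in the same operation. The closest known reaction types are the dirhodium/chiral zirconium-BINOL co-catalysed three-component coupling of aryl diazo esters, alcohols and aldehydes (trapping of alcoholic oxonium ylides, an interrupted O–H insertion) and the Rh-catalysed intramolecular phenol O–H insertion of 2-hydroxyaryl diazo ketones to benzofuran-3(2H)-ones; new here are the tethered phenolic O–H, the diaryl diazo ketone and the electron-rich aldehyde. The quaternary centre C2 is set by the catalyst: the planar benzofuran-3-olate is held in the chiral pocket so that only one face is open to the coordinated aldehyde (2S expected with the chosen ligand enantiomer), and the flavan stereocentres, six or more bonds away, are not relied on. The carbinol centre C2′ should follow from a closed chair (Zimmerman–Traxler) transition state with the aryl group of 9 equatorial (drawn as S); its configuration is of no consequence because it is ionised in step 9. The step needs chemoselectivity for O–H attack over 1,5 C–H insertion into the CH2 of the flanking benzyl ethers, over ylide formation at the ortho benzyl ether oxygen and over carbonyl-ylide formation with 9; the free phenol is hydrogen-bonded to the ketone and sits next to the carbene carbon, O–H capture is the fastest of these processes for donor/acceptor carbenes under Rh2(OAc)4, and slow addition keeps 8 dilute. Trapping must also outrun the 1,2-proton shift, which the excess of Lewis-acid-bound aldehyde favours, and if the shift occurs the resulting 3-hydroxybenzofuran is still an enol that can add to the activated aldehyde.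

Step 8
Reactants: 11 hepta-O-benzyl aldol adduct
Product: 12 (2S)-4,6-dihydroxy-2-[(S)-hydroxy(4-hydroxyphenyl)methyl]-2-[(2R,3S)-3,5,7-trihydroxy-2-(4-hydroxyphenyl)chroman-8-yl]benzofuran-3(2H)-one
Conditions: H2 (1 atm), Pd(OH)2/C, THF/MeOH (1:1), rt
Reagents that add atoms: none
Why: Catalytic hydrogenolysis should cleave the six aryl benzyl ethers and the alkyl benzyl ether under neutral conditions, under which the hindered secondary benzylic alcohol, the tertiary α-keto aryl ether and the flavan C2–O bond are expected to persist.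

Step 9
Reactants: 12 octahydroxy aldol adduct
Product: 13 target spirobiflavonoid CNP0228515.1 (spiro carbon S; dihydrofuran CH S; flavan 2R,3S)
Conditions: PPTS (0.2 equiv), MeCN, 40 °C
Reagents that add atoms: none
Why: Mild acid ionises the 4-hydroxybenzylic alcohol to a protonated para-quinone methide that the flanking 7-OH captures in a 5-exo-trig SN1 cycloetherification; the new CH(aryl) centre is set by substrate control from the adjacent spiro carbon, the aryl group taking the face next to the small ring oxygen O1 and away from the C3 carbonyl (2′S), which is also expected to be the more stable arrangement.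

**Compound list**

1 | (+)-afzelechin, (2R,3S)-2-(4-hydroxyphenyl)chromane-3,5,7-triol | Oc1cc(O)c2c(c1)O[C@H](c1ccc(O)cc1)[C@@H](O)C2 | starting material
2 | (2R,3S)-3,5,7-tris(benzyloxy)-2-[4-(benzyloxy)phenyl]chromane | C(c1ccccc1)Oc1cc(OCc2ccccc2)c2c(c1)O[C@H](c1ccc(OCc3ccccc3)cc1)[C@@H](OCc1ccccc1)C2 | intermediate
3 | (2R,3S)-3,5,7-tris(benzyloxy)-2-[4-(benzyloxy)phenyl]-8-bromochromane | C(c1ccccc1)Oc1cc(OCc2ccccc2)c2c(c1Br)O[C@H](c1ccc(OCc3ccccc3)cc1)[C@@H](OCc1ccccc1)C2 | intermediate
4 | 1-[2,4-bis(benzyloxy)-6-hydroxyphenyl]ethan-1-one | CC(=O)c1c(O)cc(OCc2ccccc2)cc1OCc1ccccc1 | starting material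
5 | 1-[2,4-bis(benzyloxy)-6-{[2-(trimethylsilyl)ethoxy]methoxy}phenyl]ethan-1-one | CC(=O)c1c(OCOCC[Si](C)(C)C)cc(OCc2ccccc2)cc1OCc1ccccc1 | intermediate
6 | aryl benzyl ketone: flavan C8–CH2–C(=O)–aryl with SEM ether | O=C(Cc1c(OCc2ccccc2)cc(OCc2ccccc2)c2c1O[C@H](c1ccc(OCc3ccccc3)cc1)[C@@H](OCc1ccccc1)C2)c1c(OCOCC[Si](C)(C)C)cc(OCc2ccccc2)cc1OCc1ccccc1 | intermediate
7 | α-diazo ketone with SEM ether | O=C(C(=[N+]=[N-])c1c(OCc2ccccc2)cc(OCc2ccccc2)c2c1O[C@H](c1ccc(OCc3ccccc3)cc1)[C@@H](OCc1ccccc1)C2)c1c(OCOCC[Si](C)(C)C)cc(OCc2ccccc2)cc1OCc1ccccc1 | intermediate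
8 | α-diazo ketone with free ortho phenol | O=C(C(=[N+]=[N-])c1c(OCc2ccccc2)cc(OCc2ccccc2)c2c1O[C@H](c1ccc(OCc3ccccc3)cc1)[C@@H](OCc1ccccc1)C2)c1c(O)cc(OCc2ccccc2)cc1OCc1ccccc1 | intermediate
9 | 4-(benzyloxy)benzaldehyde | O=Cc1ccc(OCc2ccccc2)cc1 | starting material
10 | oxonium ylide: 4,6-bis(benzyloxy)-2-(flavan-8-yl)-1H-benzofuran-1-ium-3-olate | [O-]C1=C(c2c(OCc3ccccc3)cc(OCc3ccccc3)c3c2O[C@H](c2ccc(OCc4ccccc4)cc2)[C@@H](OCc2ccccc2)C3)[OH+]c2cc(OCc3ccccc3)cc(OCc3ccccc3)c12 | intermediate
11 | (2S)-4,6-bis(benzyloxy)-2-{(S)-[4-(benzyloxy)phenyl](hydroxy)methyl}-2-{(2R,3S)-3,5,7-tris(benzyloxy)-2-[4-(benzyloxy)phenyl]chroman-8-yl}benzofuran-3(2H)-one | O=C1c2c(OCc3ccccc3)cc(OCc3ccccc3)cc2O[C@]1([C@@H](O)c1ccc(OCc2ccccc2)cc1)c1c(OCc2ccccc2)cc(OCc2ccccc2)c2c1O[C@H](c1ccc(OCc3ccccc3)cc1)[C@@H](OCc1ccccc1)C2 | intermediate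
12 | (2S)-4,6-dihydroxy-2-[(S)-hydroxy(4-hydroxyphenyl)methyl]-2-[(2R,3S)-3,5,7-trihydroxy-2-(4-hydroxyphenyl)chroman-8-yl]benzofuran-3(2H)-one | O=C1c2c(O)cc(O)cc2O[C@]1([C@@H](O)c1ccc(O)cc1)c1c(O)cc(O)c2c1O[C@H](c1ccc(O)cc1)[C@@H](O)C2 | intermediate
13 | target CNP0228515.1: spiro carbon S, dihydrofuran CH(aryl) S with the aryl cis to the benzofuranone ring oxygen, flavan 2R,3S | O=C1c2c(O)cc(O)cc2O[C@]12c1c(cc(O)c3c1O[C@H](c1ccc(O)cc1)[C@@H](O)C3)O[C@H]2c1ccc(O)cc1 | target

**Summary**

Total step count: 9. Longest linear sequence: 8 steps (1 → 2 → 3 → 6 → 7 → 8 → 11 → 12 → 13).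

Steps most likely to fail:

1. Step 7 (proposed new method). The ylide may undergo 1,2-proton shift before it meets the weakly electrophilic aldehyde, the chelating 2-hydroxyaryl ketone may sequester the zirconium catalyst, or facial control at the quaternary centre may be poor. Fallback from 8, returning at 11: 8 would be cyclised with Rh2(OAc)4 alone in CH2Cl2 (plain intramolecular phenol O–H insertion) to the enolisable 2-aryl-benzofuran-3(2H)-one F1. This would be silylated (Me3SiCl, Et3N) to the 3-(trimethylsilyloxy)benzofuran F2. A Mukaiyama aldol addition of F2 to 9 under the zirconium 3,3′-diiodo-BINOLate of the appropriate handedness, with propanol as proton source, should then give 11. If face selection is poor, the C2 epimer would be removed by chromatography.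

2. Step 4. Oxidative addition and reductive elimination at the electron-rich, di-ortho-oxygenated bromide may be slow, so that proto-debromination or ketone self-condensation takes over. Fallback from 3 and 5, returning at 6: 5 would be oxidised with SeO2 (dioxane, pyridine, 90 °C) to the aryl glyoxal F3. Bromine–lithium exchange of 3 (n-BuLi, THF, −78 °C) would give the 8-lithioflavan F4, which would be added to the aldehyde group of anhydrous F3 to give the α-hydroxy ketone F5 as a mixture of carbinol epimers. Reductive removal of the α-hydroxyl with SmI2 (THF/MeOH, −78 °C) should give 6.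

3. Step 6. Fragmentation of the SEM group may need heat, with thermal or base-induced loss of the diazo group. Fallback from 6, returning at 8: the SEM group would be removed before the diazo group is present (1 M HCl, MeOH/THF, 40 °C) to give the phenol ketone F6. Its dianion (LiN(SiMe3)2, 2.2 equiv, THF, −78 °C) would be acylated with 2,2,2-trifluoroethyl trifluoroacetate to the α-trifluoroacetyl ketone F7. Detrifluoroacetylative diazo transfer (MsN3, Et3N, H2O, MeCN) should then give 8.

**Further compounds**

F1 | step 7 | 4,6-bis(benzyloxy)-2-{(2R,3S)-3,5,7-tris(benzyloxy)-2-[4-(benzyloxy)phenyl]chroman-8-yl}benzofuran-3(2H)-one (C2 epimers) | O=C1c2c(OCc3ccccc3)cc(OCc3ccccc3)cc2OC1c1c(OCc2ccccc2)cc(OCc2ccccc2)c2c1O[C@H](c1ccc(OCc3ccccc3)cc1)[C@@H](OCc1ccccc1)C2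
F2 | step 7 | 4,6-bis(benzyloxy)-2-(flavan-8-yl)-3-(trimethylsilyloxy)benzofuran | C[Si](C)(C)Oc1c(-c2c(OCc3ccccc3)cc(OCc3ccccc3)c3c2O[C@H](c2ccc(OCc4ccccc4)cc2)[C@@H](OCc2ccccc2)C3)oc2cc(OCc3ccccc3)cc(OCc3ccccc3)c12
F3 | step 4 | 2-[2,4-bis(benzyloxy)-6-{[2-(trimethylsilyl)ethoxy]methoxy}phenyl]-2-oxoacetaldehyde | O=CC(=O)c1c(OCOCC[Si](C)(C)C)cc(OCc2ccccc2)cc1OCc1ccccc1
F4 | step 4 | {(2R,3S)-3,5,7-tris(benzyloxy)-2-[4-(benzyloxy)phenyl]chroman-8-yl}lithium | [Li]c1c(OCc2ccccc2)cc(OCc2ccccc2)c2c1O[C@H](c1ccc(OCc3ccccc3)cc1)[C@@H](OCc1ccccc1)C2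
F5 | step 4 | α-hydroxy ketone, 2-hydroxy analogue of 6 (carbinol epimers) | O=C(C(O)c1c(OCc2ccccc2)cc(OCc2ccccc2)c2c1O[C@H](c1ccc(OCc3ccccc3)cc1)[C@@H](OCc1ccccc1)C2)c1c(OCOCC[Si](C)(C)C)cc(OCc2ccccc2)cc1OCc1ccccc1
F6 | step 6 | 1-[2,4-bis(benzyloxy)-6-hydroxyphenyl]-2-{(2R,3S)-3,5,7-tris(benzyloxy)-2-[4-(benzyloxy)phenyl]chroman-8-yl}ethan-1-one | O=C(Cc1c(OCc2ccccc2)cc(OCc2ccccc2)c2c1O[C@H](c1ccc(OCc3ccccc3)cc1)[C@@H](OCc1ccccc1)C2)c1c(O)cc(OCc2ccccc2)cc1OCc1ccccc1
F7 | step 6 | α-trifluoroacetyl derivative of F6 (epimers at the α-carbon) | O=C(C(C(=O)C(F)(F)F)c1c(OCc2ccccc2)cc(OCc2ccccc2)c2c1O[C@H](c1ccc(OCc3ccccc3)cc1)[C@@H](OCc1ccccc1)C2)c1c(O)cc(OCc2ccccc2)cc1OCc1ccccc1
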